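## Retrosynthetic overview

Locants are those of the target as 7-oxabicyclo[4.1.0]hept-3-en-2-one: C1 farnesyl-bearing oxirane carbon, C2 C=O, C3 =CH, C4 C–ethyl, C5 CHOH, C6 oxirane CH.
1. Target ⇐ saturated epoxy ketone (Saegusa–Ito dehydrogenation C3–C4, last) ⇐ 4-hydroxy-5-ethyl-2-farnesylcyclohex-2-enone (Weitz–Scheffer epoxidation of C1=C6, after a lipase resolution).
2. That cyclohexenone ⇐ one Diels–Alder reaction that makes C3–C4 and C5–C6 together: a 1-methoxy-3-silyloxy-2-farnesylbuta-1,3-diene (C3, C2, C1, C6) plus B-[(E)-but-1-enyl]-9-BBN (C4, C5, ethyl). Boron activates the dienophile and is the masked C5 hydroxyl; methoxy and silyl leave when the enone is released.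
3. Enabling feature: in the six-membered ring the C2 carbonyl and the oxygen-bearing C6 flank the farnesyl-bearing C1, which is the 1,3-dioxygenation of an electron-rich diene C3=C2(O)–C1=C6(O). The carbinol C5 lies next to C6 and para to C2, exactly where a polarised cycloaddition puts the boron-bearing carbon.
4. Diene ⇐ (5E,9E)-farnesylacetone (C1, C2, C3, chain) + trimethyl orthoformate (C6), through the more substituted silyl enol ether.
5. Ring order: carbocycle first (step 4), oxirane second (step 7), C3=C4 last, so that no intermediate can tautomerise to a phenol or hydroquinone.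

Key step: step 4

Remark: (5E,9E)-farnesylacetone is taken as commercially available in isomerically pure form.
Remark: Far = (2E,6E)-3,7,11-trimethyldodeca-2,6,10-trien-1-yl (farnesyl); ring locants in the Why lines are target locants unless a compound name says otherwise.
Remark: the sense of the lipase resolution in step 6 is assumed from the usual size rule for secondary alcohols (the enantiomer with an S carbinol is acetylated).

## Route

Step 1
Reactants: 1 (5E,9E)-6,10,14-trimethylpentadeca-5,9,13-trien-2-one (farnesylacetone)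
Product: 2 trimethyl{[(2Z,5E,9E)-6,10,14-trimethylpentadeca-2,5,9,13-tetraen-2-yl]oxy}silane
Conditions: Me3SiCl, NaI, Et3N, MeCN, 25 °C
Reagents that add atoms: chlorotrimethylsilane, C[Si](C)(C)Cl
Why: Thermodynamic silyl enol ether formation (soft enolisation by Me3SiI made in situ, equilibrating) should give mainly the more substituted enol ether, which fixes the later C–C bond formation at the methylene carbon that becomes C1; no stereocentre is formed and the minor terminal isomer is removed after step 2.

Step 2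
Reactants: 2 trimethyl{[(2Z,5E,9E)-6,10,14-trimethylpentadeca-2,5,9,13-tetraen-2-yl]oxy}silane; 3 trimethyl orthoformate
Product: 4 rac-(5E,9E)-3-(dimethoxymethyl)-6,10,14-trimethylpentadeca-5,9,13-trien-2-one
Conditions: TMSOTf (catalytic), CH2Cl2, −78 °C
Reagents that add atoms: none
Why: Mukaiyama aldol-type reaction of a silyl enol ether with the dimethoxycarbenium ion from an ortho ester installs the masked formyl carbon that becomes C6; the new stereocentre is racemic and is erased in step 3, and the weakly electrophilic carbenium ion should spare the chain alkenes.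

Step 3
Reactants: 4 rac-(5E,9E)-3-(dimethoxymethyl)-6,10,14-trimethylpentadeca-5,9,13-trien-2-one
Product: 6 (1E)-3-(tert-butyldimethylsilyloxy)-2-Far-1-methoxybuta-1,3-diene, via (3E)-3-Far-4-methoxybut-3-en-2-one 5 (not isolated)
Conditions: TBSOTf (2.3 equiv), Et3N (3.5 equiv), Et2O, 0 to 25 °C
Reagents that add atoms: tert-butyldimethylsilyl trifluoromethanesulfonate, CC(C)(C)[Si](C)(C)OS(=O)(=O)C(F)(F)F
Why: Silyl triflate/amine-induced loss of methanol from the β-keto acetal (acetal-to-enol-ether elimination) gives the (E)-β-methoxy enone, whose methyl ketone is then enol-silylated on its only enolisable side (silyl enol ether formation) to give the 1-methoxy-3-silyloxy diene; no stereocentre is formed.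

Step 4
Reactants: 6 (1E)-3-(tert-butyldimethylsilyloxy)-2-Far-1-methoxybuta-1,3-diene; 7 but-1-yne; 8 9-borabicyclo[3.3.1]nonane (9-BBN-H, as dimer)
Product: 11 rac-(1R,6S)-4-(tert-butyldimethylsilyloxy)-6-ethyl-3-Far-2-methoxycyclohex-3-en-1-ol (C2 epimers), via 9-[(1E)-but-1-en-1-yl]-9-borabicyclo[3.3.1]nonane 9 (not isolated), via cyclohexenylborane cycloadduct 10 (not isolated)
Conditions: 7 (excess), 8, THF, 0 to 25 °C; excess alkyne removed; 6, THF, 25 to 50 °C; NaBO3·4H2O, THF/H2O, 25 °C
Reagents that add atoms: sodium perborate tetrahydrate, [Na+].[Na+].O[B-]1(O)OO[B-](O)(O)OO1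
Why: Monohydroboration of excess but-1-yne by 9-BBN-H (syn, anti-Markovnikov) gives the (E)-alkenylborane 9, which adds to diene 6 in a thermal Diels–Alder reaction, the closest known reaction type being the [4+2] cycloaddition of B-alkenyl-9-borabicyclononanes with acyclic 1,3-dienes followed by oxidation of the C–B bond. The six-membered ring closes in a concerted but asynchronous suprafacial [4+2] mode: the CH2 terminus of the diene, made nucleophilic by the neighbouring silyloxy group and the vinylogous methoxy group, bonds to the ethyl-bearing β-carbon of 9 (conjugated with the empty boron p orbital) to give C3–C4, and the methoxy-bearing terminus bonds to the boron-bearing carbon to give C5–C6. This matched polarisation is what should secure the regiochemistry the step needs (boron next to C6 and para to C2) against the steric preference of the borabicyclononyl group for an unsubstituted diene terminus. The trans relation of ethyl at C4 and boron at C5 follows stereospecifically from the (E) geometry of 9, the methoxy-bearing centre forms as an endo/exo mixture that is lost in step 5, and the product is racemic. Perborate then replaces boron by hydroxyl with retention at C5 under conditions that leave the silyl enol ether intact and forestall boron–methoxy β-elimination. The three trisubstituted chain alkenes are spectators, since no B–H bond is left after the hydroboration stage and unactivated alkenes do not compete with the electron-rich diene.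

Step 5
Reactants: 11 rac-(1R,6S)-4-(tert-butyldimethylsilyloxy)-6-ethyl-3-Far-2-methoxycyclohex-3-en-1-ol (C2 epimers)
Product: 12 rac-(4R,5S)-5-ethyl-2-Far-4-hydroxycyclohex-2-en-1-one
Conditions: 0.1 M HCl, THF/H2O, 0 °C
Reagents that add atoms: none
Why: Acid unmasking of a 1-alkoxy-3-silyloxy-diene cycloadduct (ionisation of the allylic methoxy group assisted by the silyl enol ether, then desilylation) gives the 2-substituted enone with C1=C6 in conjugation; the two carbinol-side centres are untouched, the C6 epimers converge, and cold dilute acid should avoid dehydration to a phenol.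

Step 6
Reactants: 12 rac-(4R,5S)-5-ethyl-2-Far-4-hydroxycyclohex-2-en-1-one
Product: 13 (4R,5S)-5-ethyl-2-Far-4-hydroxycyclohex-2-en-1-one
Conditions: Burkholderia cepacia lipase, vinyl acetate, tert-butyl methyl ether, 30 °C, stopped just past half conversion
Reagents that add atoms: none
Why: Lipase-catalysed kinetic resolution by irreversible acetylation (enzymatic transesterification) should, by the size rule with the ethyl-bearing ring carbon as the large group, acetylate the enantiomer with an S carbinol and leave 13, which fixes the absolute configuration of C5 of the target; no new stereocentre is formed.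

Step 7
Reactants: 13 (4R,5S)-5-ethyl-2-Far-4-hydroxycyclohex-2-en-1-one
Product: 14 (1R,4S,5R,6R)-4-ethyl-1-Far-5-hydroxy-7-oxabicyclo[4.1.0]heptan-2-one
Conditions: tBuOOH (anhydrous, in decane), DBU, CH2Cl2, 0 °C
Reagents that add atoms: tert-butyl hydroperoxide, CC(C)(C)OO
Why: Weitz–Scheffer nucleophilic epoxidation of the only enone sets C1 and C6 together, since the peroxide anion should add to C6 trans to the C4 ethyl group (the usual preference of 5-substituted cyclohexenones such as carvone) and on the face of the hydrogen-bond-donating C5 hydroxyl, two effects that reinforce each other and give the oxirane syn to the hydroxyl.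

Step 8
Reactants: 14 (1R,4S,5R,6R)-4-ethyl-1-Far-5-hydroxy-7-oxabicyclo[4.1.0]heptan-2-one
Product: 17 (1R,5R,6R)-4-ethyl-1-Far-5-hydroxy-7-oxabicyclo[4.1.0]hept-3-en-2-one (target), via 2,5-bis(trimethylsilyloxy) enol ether 15 (not isolated), via 5-O-trimethylsilyl enone 16 (not isolated)
Conditions: LiN(SiMe3)2 (2.2 equiv), Me3SiCl, THF, −78 °C; Pd(OAc)2, MeCN, 25 °C; citric acid, MeOH, 0 °C
Reagents that add atoms: none
Why: Saegusa–Ito oxidation, in which enol silylation can only occur toward C3 (C1 is quaternary) with transient O-silylation of the hydroxyl, and the palladium enolate loses the C4 hydrogen by β-hydride elimination to give the C3=C4 enone; the C4 centre is erased, C1, C5 and C6 are untouched (a syn hydroxy epoxide cannot undergo Payne rearrangement), and mild acidic methanolysis frees the hydroxyl.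

## Compound list

1 | (5E,9E)-6,10,14-trimethylpentadeca-5,9,13-trien-2-one (farnesylacetone) | CC(=O)CC/C=C(\C)CC/C=C(\C)CCC=C(C)C | starting material
2 | trimethyl{[(2Z,5E,9E)-6,10,14-trimethylpentadeca-2,5,9,13-tetraen-2-yl]oxy}silane | C/C(O[Si](C)(C)C)=C/C/C=C(\C)CC/C=C(\C)CCC=C(C)C | intermediate
3 | trimethyl orthoformate | COC(OC)OC | starting material
4 | rac-(5E,9E)-3-(dimethoxymethyl)-6,10,14-trimethylpentadeca-5,9,13-trien-2-one | CC(=O)C(C(OC)OC)C/C=C(\C)CC/C=C(\C)CCC=C(C)C | intermediate
5 | (3E)-3-Far-4-methoxybut-3-en-2-one (not isolated) | CO/C=C(\C/C=C(\C)CC/C=C(\C)CCC=C(C)C)C(C)=O | intermediate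
6 | (1E)-3-(tert-butyldimethylsilyloxy)-2-Far-1-methoxybuta-1,3-diene | CO/C=C(\C/C=C(\C)CC/C=C(\C)CCC=C(C)C)C(=C)O[Si](C)(C)C(C)(C)C | intermediate
7 | but-1-yne | CCC#C | starting material
8 | 9-borabicyclo[3.3.1]nonane (9-BBN-H, used as dimer) | B1C2CCCC1CCC2 | starting material
9 | 9-[(1E)-but-1-en-1-yl]-9-borabicyclo[3.3.1]nonane (not isolated) | CC/C=C/B1C2CCCC1CCC2 | intermediate
10 | 9-[rac-(1R,6S)-4-(tert-butyldimethylsilyloxy)-6-ethyl-3-Far-2-methoxycyclohex-3-en-1-yl]-9-borabicyclo[3.3.1]nonane (C2 epimers, racemate, one enantiomer drawn, not isolated) | CC[C@H]1CC(O[Si](C)(C)C(C)(C)C)=C(C/C=C(\C)CC/C=C(\C)CCC=C(C)C)C(OC)[C@@H]1B1C2CCCC1CCC2 | intermediate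
11 | rac-(1R,6S)-4-(tert-butyldimethylsilyloxy)-6-ethyl-3-Far-2-methoxycyclohex-3-en-1-ol (C2 epimers, racemate, one enantiomer drawn) | CC[C@H]1CC(O[Si](C)(C)C(C)(C)C)=C(C/C=C(\C)CC/C=C(\C)CCC=C(C)C)C(OC)[C@@H]1O | intermediate
12 | rac-(4R,5S)-5-ethyl-2-Far-4-hydroxycyclohex-2-en-1-one (racemate, one enantiomer drawn) | CC[C@H]1CC(=O)C(C/C=C(\C)CC/C=C(\C)CCC=C(C)C)=C[C@@H]1O | intermediate
13 | (4R,5S)-5-ethyl-2-Far-4-hydroxycyclohex-2-en-1-one | CC[C@H]1CC(=O)C(C/C=C(\C)CC/C=C(\C)CCC=C(C)C)=C[C@@H]1O | intermediate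
14 | (1R,4S,5R,6R)-4-ethyl-1-Far-5-hydroxy-7-oxabicyclo[4.1.0]heptan-2-one | CC[C@H]1CC(=O)[C@]2(C/C=C(\C)CC/C=C(\C)CCC=C(C)C)O[C@@H]2[C@@H]1O | intermediate
15 | (1R,4S,5R,6R)-4-ethyl-1-Far-2,5-bis(trimethylsilyloxy)-7-oxabicyclo[4.1.0]hept-2-ene (not isolated) | CC[C@H]1C=C(O[Si](C)(C)C)[C@]2(C/C=C(\C)CC/C=C(\C)CCC=C(C)C)O[C@@H]2[C@@H]1O[Si](C)(C)C | intermediate
16 | (1R,5R,6R)-4-ethyl-1-Far-5-(trimethylsilyloxy)-7-oxabicyclo[4.1.0]hept-3-en-2-one (not isolated) | CCC1=CC(=O)[C@]2(C/C=C(\C)CC/C=C(\C)CCC=C(C)C)O[C@@H]2[C@@H]1O[Si](C)(C)C | intermediate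
17 | (1R,5R,6R)-4-ethyl-5-hydroxy-1-[(2E,6E)-3,7,11-trimethyldodeca-2,6,10-trien-1-yl]-7-oxabicyclo[4.1.0]hept-3-en-2-one (CID44566894) | CCC1=CC(=O)[C@]2(C/C=C(\C)CC/C=C(\C)CCC=C(C)C)O[C@@H]2[C@@H]1O | target

## Step count and risks

Total step count: 8. Longest linear sequence: 8 steps (1 to 17); compounds 3, 7 and 8 enter as commercial materials.

The three steps most likely to fail:

Step 4. What may go wrong: loss of regiocontrol or a slow cycloaddition, because the bulky borabicyclononyl group must approach the methoxy-substituted diene terminus, and boron–methoxy β-elimination of the cycloadduct before it is oxidised. The fallback sets out from 6 and returns at 12, with a conventional acyl-activated dienophile of the same polarisation. Diene 6 is heated with commercial (E)-hex-3-en-2-one (toluene, 110 °C) to give the silyl enol ether cycloadduct 1-[rac-(1R,6S)-4-(tert-butyldimethylsilyloxy)-6-ethyl-3-Far-2-methoxycyclohex-3-en-1-yl]ethan-1-one F1. Treatment with 0.1 M HCl in THF releases the trans acetyl enone rac-(4R,5S)-4-acetyl-5-ethyl-2-Far-cyclohex-2-en-1-one F2. A Baeyer–Villiger oxidation under alkene-sparing conditions (Me3SiOOSiMe3, catalytic TMSOTf, CH2Cl2, −40 °C; the secondary ring carbon migrates with retention) gives rac-(1R,6S)-6-ethyl-3-Far-4-oxocyclohex-2-en-1-yl acetate F3, and K2CO3 in MeOH at 0 °C gives 12.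

Step 6. What may go wrong: insufficient discrimination between the enantiomers, or very slow acylation, because the carbinol is flanked by a branched ethyl-bearing carbon. The fallback sets out from 12 and returns at 13 by classical resolution through covalent diastereomers. Racemate 12 is esterified with commercial (S)-2-methoxy-2-phenylacetic acid (DCC, DMAP, CH2Cl2). The esters (1R,6S)-6-ethyl-3-Far-4-oxocyclohex-2-en-1-yl (2S)-2-methoxy-2-phenylacetate F4 and (1S,6R)-6-ethyl-3-Far-4-oxocyclohex-2-en-1-yl (2S)-2-methoxy-2-phenylacetate F5 are separated by chromatography, and F4 is methanolysed (K2CO3, MeOH, 0 °C) to 13.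

Step 8. What may go wrong: incomplete or misdirected dehydrogenation, through complexation of divalent palladium by the chain alkenes, desilylation back to 14, or epoxide opening during enolisation. The fallback sets out from 14 and returns at 17, with a selenoxide elimination in place of the palladium-mediated step. Compound 14 is silylated (Et3SiCl, imidazole, CH2Cl2) to (1R,4S,5R,6R)-4-ethyl-1-Far-5-(triethylsilyloxy)-7-oxabicyclo[4.1.0]heptan-2-one F6. Its lithium enolate (LiN(SiMe3)2, THF, −78 °C) is trapped with PhSeCl, expected trans to the neighbouring ethyl group, to give (1R,4R,5R,6R)-4-ethyl-1-Far-3-(phenylselanyl)-5-(triethylsilyloxy)-7-oxabicyclo[4.1.0]heptan-2-one F7. Oxidation at selenium (mCPBA, 1 equiv, CH2Cl2, −78 °C, then iPr2NH and warming) should trigger syn elimination toward C4 and give (1R,5R,6R)-4-ethyl-1-Far-5-(triethylsilyloxy)-7-oxabicyclo[4.1.0]hept-3-en-2-one F8, and HF·pyridine in THF at 0 °C gives 17.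

Further compounds
F1 | step 4 | 1-[rac-(1R,6S)-4-(tert-butyldimethylsilyloxy)-6-ethyl-3-Far-2-methoxycyclohex-3-en-1-yl]ethan-1-one (C2 epimers, racemate, one enantiomer drawn) | CC[C@H]1CC(O[Si](C)(C)C(C)(C)C)=C(C/C=C(\C)CC/C=C(\C)CCC=C(C)C)C(OC)[C@@H]1C(C)=O
F2 | step 4 | rac-(4R,5S)-4-acetyl-5-ethyl-2-Far-cyclohex-2-en-1-one (racemate, one enantiomer drawn) | CC[C@H]1CC(=O)C(C/C=C(\C)CC/C=C(\C)CCC=C(C)C)=C[C@@H]1C(C)=O
F3 | step 4 | rac-(1R,6S)-6-ethyl-3-Far-4-oxocyclohex-2-en-1-yl acetate (racemate, one enantiomer drawn) | CC[C@H]1CC(=O)C(C/C=C(\C)CC/C=C(\C)CCC=C(C)C)=C[C@@H]1OC(C)=O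
F4 | step 6 | (1R,6S)-6-ethyl-3-Far-4-oxocyclohex-2-en-1-yl (2S)-2-methoxy-2-phenylacetate | CC[C@H]1CC(=O)C(C/C=C(\C)CC/C=C(\C)CCC=C(C)C)=C[C@@H]1OC(=O)[C@@H](OC)c1ccccc1
F5 | step 6 | (1S,6R)-6-ethyl-3-Far-4-oxocyclohex-2-en-1-yl (2S)-2-methoxy-2-phenylacetate | CC[C@@H]1CC(=O)C(C/C=C(\C)CC/C=C(\C)CCC=C(C)C)=C[C@H]1OC(=O)[C@@H](OC)c1ccccc1
F6 | step 8 | (1R,4S,5R,6R)-4-ethyl-1-Far-5-(triethylsilyloxy)-7-oxabicyclo[4.1.0]heptan-2-one | CC[C@H]1CC(=O)[C@]2(C/C=C(\C)CC/C=C(\C)CCC=C(C)C)O[C@@H]2[C@@H]1O[Si](CC)(CC)CC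
F7 | step 8 | (1R,4R,5R,6R)-4-ethyl-1-Far-3-(phenylselanyl)-5-(triethylsilyloxy)-7-oxabicyclo[4.1.0]heptan-2-one (C3 epimers) | CC[C@H]1C([Se]c3ccccc3)C(=O)[C@]2(C/C=C(\C)CC/C=C(\C)CCC=C(C)C)O[C@@H]2[C@@H]1O[Si](CC)(CC)CC
F8 | step 8 | (1R,5R,6R)-4-ethyl-1-Far-5-(triethylsilyloxy)-7-oxabicyclo[4.1.0]hept-3-en-2-one | CCC1=CC(=O)[C@]2(C/C=C(\C)CC/C=C(\C)CCC=C(C)C)O[C@@H]2[C@@H]1O[Si](CC)(CC)CC
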